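**Retrosynthetic overview (disconnections listed from the bought material towards the target)**

1. Rings A and B, C4, C5, C10 and all 20 skeletal carbons (furan included) are bought in (+)-lambertianic acid 1; no carbocycle is built.
2. C7–O disconnection: 1 → allylic alcohol 2 → exocyclic enone 3 → conjugated enone acid 4 (C9 becomes sp2 and is re-set later).
3. C7/C19 reduction and acetyl loading: 4 → diol 5 → diacetate 6.
4. C9–O and C8–O (trans-diaxial pair): 6 → α-epoxide 7 → acetoxonium ion 8 → hydroxy acetate 9 → ketone 10.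
5. Key disconnection C13–O9: 10 → oxocarbenium ion 11 → spiro ether 12 → target 13; the tetrahydrofuran (ring C) and the dihydrofuran (ring D) arise together, last, in the light-driven step.

Assumption: (+)-lambertianic acid (normal labdane series, main resin acid of Siberian pine) is taken as an inexpensive commercial chiral-pool material; atom labels are labdane numbers.

**Route**

Step 1
Reactants: 1 (+)-lambertianic acid (15,16-epoxylabda-8(17),13(16),14-trien-19-oic acid)
Product: 2 7α-hydroxy-15,16-epoxylabda-8(17),13(16),14-trien-19-oic acid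
Conditions: SeO2 (0.3 equiv), t-BuOOH (2.5 equiv), CH2Cl2, rt
Reagents that add atoms: selenium dioxide, O=[Se]=O (transfers the oxygen); tert-butyl hydroperoxide, CC(C)(C)OO (re-oxidant, ultimate oxygen source)
Why: Riley-type allylic oxidation (ene reaction, then [2,3]-sigmatropic shift) attacks the ring CH2 next to the 1,1-disubstituted alkene and delivers oxygen axially (7α); this carbinol centre is only transient.

Step 2
Reactants: 2 7α-hydroxy-15,16-epoxylabda-8(17),13(16),14-trien-19-oic acid
Product: 4 7-oxo-15,16-epoxylabda-8,13(16),14-trien-19-oic acid, via exocyclic enone acid 3 (not isolated)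
Conditions: DMP, CH2Cl2, rt; filter, concentrate; then RhCl3·3H2O (5 mol %), EtOH, 75 °C
Reagents that add atoms: none
Why: Dess–Martin oxidation gives the exocyclic enone 3, and rhodium-hydride addition–elimination (exo-to-endo alkene isomerisation) moves the double bond to the more stable tetrasubstituted, conjugated C8=C9 position; C9 is flattened here and re-set in step 5.

Step 3
Reactants: 4 7-oxo-15,16-epoxylabda-8,13(16),14-trien-19-oic acid
Product: 5 15,16-epoxylabda-8,13(16),14-triene-7β,19-diol
Conditions: LiAlH4 (4 equiv), THF, 0 → 60 °C; then H2O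
Reagents that add atoms: none
Why: Hydride reduction in which 1,2-addition to the enone from the α face (axial attack, away from the C10-methyl face) gives the pseudo-equatorial 7β-alcohol, while the C19 acid is reduced to the primary alcohol in the same pot.

Step 4
Reactants: 5 15,16-epoxylabda-8,13(16),14-triene-7β,19-diol
Product: 6 7β,19-diacetoxy-15,16-epoxylabda-8,13(16),14-triene
Conditions: Ac2O, pyridine, DMAP (cat.), CH2Cl2, rt
Reagents that add atoms: acetic anhydride, CC(=O)OC(C)=O
Why: DMAP-catalysed acylation of both hydroxyls; the C7 acetate is the later neighbouring group and the source of the C8 acetate, and the C19 acetate protects the primary alcohol.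

Step 5
Reactants: 6 7β,19-diacetoxy-15,16-epoxylabda-8,13(16),14-triene
Product: 9 8β,19-diacetoxy-15,16-epoxylabda-13(16),14-diene-7β,9α-diol, via 8α,9α-epoxide 7 (not isolated), via acetoxonium ion 8 (not isolated)
Conditions: m-CPBA (1.05 equiv), NaHCO3, CH2Cl2, −30 °C; filter; then TsOH·H2O (10 mol %), THF/H2O (20:1), 0 °C
Reagents that add atoms: 3-chloroperbenzoic acid, OOC(=O)c1cccc(Cl)c1; water, O
Why: Prilezhaev epoxidation of the tetrasubstituted alkene (faster than attack on the 3-alkylfuran) occurs on the α face, away from the C10 methyl and the 7β-acetate, which fixes C9–O as α; acid then opens 7 at C8 trans-diaxially with backside participation of the 7β-acetate carbonyl (Woodward–Prévost-type ion 8, inversion at C8, so C8–O is β), and water cleaves 8 to the axial tertiary acetate and the equatorial 7β-alcohol (axial-ester rule of ortho-ester opening).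

Step 6
Reactants: 9 8β,19-diacetoxy-15,16-epoxylabda-13(16),14-diene-7β,9α-diol
Product: 10 8β,19-diacetoxy-9α-hydroxy-15,16-epoxylabda-13(16),14-dien-7-one
Conditions: DMP, pyridine, CH2Cl2, 0 °C → rt (crude 9 used at once)
Reagents that add atoms: none
Why: Dess–Martin oxidation of the only secondary alcohol; the tertiary 9-OH, both acetates and the furan are inert, and no stereocentre is touched.

Step 7
Reactants: 10 8β,19-diacetoxy-9α-hydroxy-15,16-epoxylabda-13(16),14-dien-7-one
Product: 12 (13R)-8β,19-diacetoxy-9α,13:15,16-diepoxylabd-14-en-7-one, via oxocarbenium ion 11 (not isolated)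
Conditions: Co(C32H46N2O2) [divalent cobalt complex of N,N'-bis(3,5-di-tert-butylsalicylidene)ethane-1,2-diamine] (5 mol %), 10-phenylphenothiazine (5 mol %), 2,4,6-collidinium triflate (0.5 equiv), 2,4,6-collidine (0.5 equiv), 4 Å MS, CH2Cl2, 390 nm LEDs, 0 °C
Reagents that add atoms: none
Why: Proposed new method: light-driven cobalt-hydride hydrogen-atom transfer/radical-polar crossover applied to a furan C=C bond (closest known reaction type: photoredox/cobalt/Brønsted-acid Markovnikov hydroalkoxylation of unactivated alkenes and the cobalt–salen cycloetherification of alkenols); excited phenothiazine reduces divalent to monovalent cobalt, protonation by collidinium gives a trivalent cobalt hydride that delivers H• to the furan α-carbon C16 (leaving the more substituted, oxygen-stabilised allyl radical), the phenothiazine radical cation oxidises that radical to 11, and the axial 9α-OH captures 11 at C13 in a 5-exo closure (an adduct from H• delivery to C15 has no ring-closing exit and returns to 10) before collidine removes the proton, so the photon pays for the lost furan aromaticity and the weakly acidic medium blocks the acid-catalysed return to the furan; C13 is set by substrate control, because the flat cation turns its unsubstituted O–C16 edge toward the C17-methyl side and its C14–C15 edge toward C1 during capture, which gives 13R.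

Step 8
Reactants: 12 (13R)-8β,19-diacetoxy-9α,13:15,16-diepoxylabd-14-en-7-one
Product: 13 (13R)-8β-acetoxy-19-hydroxy-9α,13:15,16-diepoxylabd-14-en-7-one
Conditions: K2CO3 (0.2 equiv), MeOH, 0 °C
Reagents that add atoms: none
Why: Base-catalysed transesterification (Zemplén-type) removes the primary C19 acetate much faster than the axial tertiary C8 acetate flanked by two fully substituted carbons; the spiro enol ether is base-stable, C9 is now an ether (no retro-aldol), and no stereocentre is involved.

**Compound list**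

1 | (+)-lambertianic acid; 15,16-epoxylabda-8(17),13(16),14-trien-19-oic acid (4S,5R,9S,10R) | C=C1CC[C@H]2[C@@](C)(C(=O)O)CCC[C@]2(C)[C@H]1CCc1ccoc1 | starting material
2 | 7α-hydroxy-15,16-epoxylabda-8(17),13(16),14-trien-19-oic acid | C=C1[C@H](O)C[C@H]2[C@@](C)(C(=O)O)CCC[C@]2(C)[C@H]1CCc1ccoc1 | intermediate
3 | 7-oxo-15,16-epoxylabda-8(17),13(16),14-trien-19-oic acid (exocyclic enone acid) | C=C1C(=O)C[C@H]2[C@@](C)(C(=O)O)CCC[C@]2(C)[C@H]1CCc1ccoc1 | intermediate
4 | 7-oxo-15,16-epoxylabda-8,13(16),14-trien-19-oic acid | CC=1C(=O)C[C@H]2[C@@](C)(C(=O)O)CCC[C@]2(C)C=1CCc1ccoc1 | intermediate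
5 | 15,16-epoxylabda-8,13(16),14-triene-7β,19-diol | CC=1[C@@H](O)C[C@H]2[C@@](C)(CO)CCC[C@]2(C)C=1CCc1ccoc1 | intermediate
6 | 7β,19-diacetoxy-15,16-epoxylabda-8,13(16),14-triene | CC=1[C@@H](OC(C)=O)C[C@H]2[C@@](C)(COC(C)=O)CCC[C@]2(C)C=1CCc1ccoc1 | intermediate
7 | 7β,19-diacetoxy-8α,9α:15,16-diepoxylabda-13(16),14-diene | C[C@@]12[C@@H](OC(C)=O)C[C@H]3[C@@](C)(COC(C)=O)CCC[C@]3(C)[C@]1(CCc1ccoc1)O2 | intermediate
8 | 7β,8β-acetoxonium ion (2-methyl-1,3-dioxolan-2-ylium bridging O7 and O8) of 19-acetoxy-9α-hydroxy-15,16-epoxylabda-13(16),14-diene | CC1=[O+][C@@]2(C)[C@@H](O1)C[C@H]3[C@@](C)(COC(C)=O)CCC[C@]3(C)[C@@]2(O)CCc2ccoc2 | intermediate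
9 | 8β,19-diacetoxy-15,16-epoxylabda-13(16),14-diene-7β,9α-diol | CC(=O)O[C@@]1(C)[C@@H](O)C[C@H]2[C@@](C)(COC(C)=O)CCC[C@]2(C)[C@@]1(O)CCc1ccoc1 | intermediate
10 | 8β,19-diacetoxy-9α-hydroxy-15,16-epoxylabda-13(16),14-dien-7-one | CC(=O)O[C@@]1(C)C(=O)C[C@H]2[C@@](C)(COC(C)=O)CCC[C@]2(C)[C@@]1(O)CCc1ccoc1 | intermediate
11 | C16-hydro 2H-furanium (oxocarbenium) ion derived from 10 | CC(=O)O[C@@]1(C)C(=O)C[C@H]2[C@@](C)(COC(C)=O)CCC[C@]2(C)[C@@]1(O)CCC1=CC=[O+]C1 | intermediate
12 | (13R)-8β,19-diacetoxy-9α,13:15,16-diepoxylabd-14-en-7-one | CC(=O)O[C@@]1(C)C(=O)C[C@H]2[C@@](C)(COC(C)=O)CCC[C@]2(C)[C@@]12CC[C@]1(C=COC1)O2 | intermediate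
13 | (13R)-8β-acetoxy-19-hydroxy-9α,13:15,16-diepoxylabd-14-en-7-one (CNP0239339.1) | CC(=O)O[C@@]1(C)C(=O)C[C@H]2[C@@](C)(CO)CCC[C@]2(C)[C@@]12CC[C@]1(C=COC1)O2 | target

**Step count and risks**

Total step count: 8. Longest linear sequence: 8 steps (1 → 13, fully linear).

Most likely to fail, first: step 7 (the proposed photochemical spirocyclisation). Hydrogen-atom transfer from a cobalt hydride to a furan is unproven and H• could go to C15. The C13 selectivity rests only on a small steric difference between the C17-methyl side and the C1 side, so the 13-epimer may form in a similar amount. The fallback uses known chemistry, sets out from 9 and comes back at 12. Sensitised photo-oxygenation of the furan of 9 (O2, tetraphenylporphyrin, visible light, i-Pr2NEt, CH2Cl2, −78 °C) gives the γ-hydroxybutenolide F1, with the carbonyl at C15 and the lactol at C16. NaBH4 (EtOH, 0 °C, then dilute acid) reduces the masked C16 aldehyde and closes the butenolide F2. Catalytic DBU (CH2Cl2, 0 °C, stopped at full conversion to limit acetyl migration from O8 to O7) lets the 9α-OH add to C13 in a reversible 5-exo oxa-Michael reaction to give the spiro-lactone F3; C13 is then under thermodynamic control, and the epimers can be separated and re-equilibrated. Disiamylborane (THF, 0 °C) reduces only the γ-lactone, to the lactol F4, and leaves both acetates. MsCl/Et3N (−20 °C) dehydrates the lactol to the enol ether alcohol F5. Pyridine-buffered Dess–Martin oxidation of the 7β-OH then gives 12.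

Second: step 5. The peracid may attack the furan, and cleavage of the acetoxonium ion may give some of the 7-acetate/8-alcohol isomer, which can also arise from 9 by acetyl migration. The fallback sets out from 5 and comes back at 9. Selective acetylation of the primary alcohol of 5 (Ac2O 1.1 equiv, pyridine, 0 °C) gives the 19-monoacetate F6. Hydroxyl-directed epoxidation with vanadyl bis(acetylacetonate) VO(C5H7O2)2 and t-BuOOH (PhMe, 0 °C), which leaves the furan alone, gives the 8β,9β-epoxide F7, syn to the 7β-OH. Dilute HClO4 in THF/H2O opens it trans-diaxially, water entering at C9 from the α face, to give the 7β,8β,9α-triol F8. MeC(OMe)3 with catalytic camphorsulfonic acid ties the cis-7β,8β-diol into the cyclic orthoacetate F9 (not isolated). Hydrolysis of F9 in 80 % aqueous AcOH gives the axial tertiary acetate and the equatorial alcohol, which is 9.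

Third: step 2. The rhodium-catalysed exo-to-endo shift of the α-methylene ketone may be slow or may damage the furan or the free acid. The fallback sets out from 1 and comes back at 4. Base-mediated alkene migration (KOC(CH3)3, DMSO, 70 °C) gives mainly the tetrasubstituted Δ8(9) acid F10, and the Δ7 isomer is recycled. Allylic oxidation of the ring CH2 at C7 (t-BuOOH, dirhodium tetrakis(caprolactamate) Rh2(C6H10NO)4 1 mol %, K2CO3, CH2Cl2, rt) then gives 4 without passing through the exocyclic enone.

**Further compounds**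

F1 | step 7 | 8β,19-diacetoxy-7β,9α,16-trihydroxylabd-13-en-15,16-olide (γ-hydroxybutenolide, C16 epimers) | CC(=O)O[C@@]1(C)[C@@H](O)C[C@H]2[C@@](C)(COC(C)=O)CCC[C@]2(C)[C@@]1(O)CCC1=CC(=O)OC1O
F2 | step 7 | 8β,19-diacetoxy-7β,9α-dihydroxylabd-13-en-15,16-olide (butenolide) | CC(=O)O[C@@]1(C)[C@@H](O)C[C@H]2[C@@](C)(COC(C)=O)CCC[C@]2(C)[C@@]1(O)CCC1=CC(=O)OC1
F3 | step 7 | (13R)-8β,19-diacetoxy-9α,13-epoxy-7β-hydroxylabdan-15,16-olide (spiro-lactone) | CC(=O)O[C@@]1(C)[C@@H](O)C[C@H]2[C@@](C)(COC(C)=O)CCC[C@]2(C)[C@@]12CC[C@]1(CC(=O)OC1)O2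
F4 | step 7 | (13R)-8β,19-diacetoxy-9α,13:15,16-diepoxylabdane-7β,15-diol (lactol, C15 epimers) | CC(=O)O[C@@]1(C)[C@@H](O)C[C@H]2[C@@](C)(COC(C)=O)CCC[C@]2(C)[C@@]12CC[C@]1(CC(O)OC1)O2
F5 | step 7 | (13R)-8β,19-diacetoxy-9α,13:15,16-diepoxylabd-14-en-7β-ol | CC(=O)O[C@@]1(C)[C@@H](O)C[C@H]2[C@@](C)(COC(C)=O)CCC[C@]2(C)[C@@]12CC[C@]1(C=COC1)O2
F6 | step 5 | 19-acetoxy-15,16-epoxylabda-8,13(16),14-trien-7β-ol | CC=1[C@@H](O)C[C@H]2[C@@](C)(COC(C)=O)CCC[C@]2(C)C=1CCc1ccoc1
F7 | step 5 | 19-acetoxy-8β,9β:15,16-diepoxylabda-13(16),14-dien-7β-ol | C[C@]12[C@@H](O)C[C@H]3[C@@](C)(COC(C)=O)CCC[C@]3(C)[C@@]1(CCc1ccoc1)O2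
F8 | step 5 | 19-acetoxy-15,16-epoxylabda-13(16),14-diene-7β,8β,9α-triol | O[C@@]1(C)[C@@H](O)C[C@H]2[C@@](C)(COC(C)=O)CCC[C@]2(C)[C@@]1(O)CCc1ccoc1
F9 | step 5 | 7β,8β-O-(1-methoxyethylidene) cyclic orthoacetate of F8 (orthoester carbon epimers) | COC1(C)O[C@@]2(C)[C@@H](O1)C[C@H]3[C@@](C)(COC(C)=O)CCC[C@]3(C)[C@@]2(O)CCc2ccoc2
F10 | step 2 | 15,16-epoxylabda-8,13(16),14-trien-19-oic acid | CC=1CC[C@H]2[C@@](C)(C(=O)O)CCC[C@]2(C)C=1CCc1ccoc1
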